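**Assumption:** atom numbers follow the 2H-chromene skeleton (O1, C2, C3, C4, C4a, C5 to C8, C8a). C9 is the carbonyl carbon on C6, C10 the carbonyl carbon on the anisyl ring, C1' the anisyl ipso carbon. The three starting materials and all reagents are taken as purchasable.

## Analysis of the target

The target is 1-(7-hydroxy-5-methoxy-2,2-dimethyl-2H-chromen-6-yl)-2-(4-methoxyphenyl)ethane-1,2-dione. It is a 2,2-dimethyl-2H-chromene whose benzene ring A is substituted at five of six positions: O1 at C8a, the pyran carbon C4 at C4a, OMe at C5, the C9–C10 diketone at C6 and OH at C7, with only C8 free. There is no stereocentre; the only geometrical element that matters on the way is the Z-configuration of an open-chain alkene that later becomes the ring bond C3=C4.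

The sensitive groups are:
- the 1,2-diketone, which is open to benzilic acid rearrangement and to C–C cleavage by base or peroxide;
- the styrene-like C3=C4 bond, which is open to electrophiles, strong acid and hydrogenation;
- the C5 methyl ether ortho to a carbonyl, which Lewis acids would cleave;
- the C7 phenol, which is hydrogen-bonded to C9 and can add to C10 as a hemiketal.

The difficulty is regiochemical. Ring A is a phloroglucinol pattern in which all three oxygens differ (ring ether, methyl ether, free phenol), and two carbon substituents must sit at defined positions between them. Chromenylation of phloroglucinol derivatives usually leaves both questions to weak directing effects.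

The strategy rests on C8a. It bears O1, is ortho to C4a and is meta to both the C5 and the C7 oxygen. A fluorine at C8a can therefore, together with the C5 methoxy group, direct lithiation to C4a. Later it can be displaced by a side-chain alkoxide at a carbon into which neither ring oxygen donates by resonance.

## Retrosynthetic reasoning

**19 from 18.** The C7 phenol is unmasked last. Until then it is carried as the methoxymethyl ether 18, because the free phenol would interfere with the metalation and the oxidation and can add to C10. The cut is the acetal O–CH2 bond. The forward step must use a protic acid, so that the C5 methyl ether ortho to C9 and the chromene double bond remain.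

**18 from 17.** C10 is taken back from carbonyl to methylene. No skeletal bond is cut; the gain is that the C6–C9 bond can be made with a plain arylacetic acid derivative. The methylene in 17 is benzylic and alpha to a ketone, so the forward oxidation has one activated site to find.

**17 from 11 and 14.** The C6–C9 bond is cut. C6 lies between the C5 methoxy group and the C7 acetal oxygen, so the aryllithium 15 should be available by directed metalation of 11. The amide 14 stops at the chelate 16 and gives the ketone only on work-up. Amide 14 comes from acid 12 through the acyl imidazolide 13. Cutting C9–C10 or C10–C1' instead would demand an acyl anion equivalent and more steps.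

**11 from 10 from 9.** Only the oxygen substituent at C7 changes. The bulky silyl ether of 9 is needed early as a steric shield that does not direct metalation. The acetal of 11 is needed late as a director. The exchange costs two steps and separates two metalations that would otherwise compete.

**9 from 7 (through 8).** The O1–C8a bond is cut, which opens the pyran ring. This is the central disconnection: it turns the heterocycle into an open-chain Z-allylic tertiary alcohol on a fluoroarene. The forward reaction has to make an electron-rich aryl fluoride accept an alkoxide. It is helped by intramolecularity, by the Z-alkene and by the meta relation of C8a to both ring oxygens. Cutting O1–C2 or C4–C4a instead would bring back the regiochemical questions of phenol alkylation or sigmatropic shift.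

**7 from 6, and 6 from 4 and 5.** The Z-alkene is traced to the alkyne 6, because cis-selective semi-hydrogenation is the most direct way to the geometry the ring closure needs. The C4–C4a bond of 6 is cut into the aryl iodide 4 and the alkynol 5, which supplies C2, C3, C4, both methyl groups and O1 in one piece.

**4 from 2 (through 3), and 2 from 1.** The C–I bond at C4a is cut. In 2 the position between fluorine and methoxy is the most acidic and the least hindered, because the silyl ether shields both of its own neighbours. Metalation to 3 and trapping with the halogen fix the carbon substituent at C4a without any isomer question. Silyl ether 2 is made from the commercial phenol 1, which already carries F, OMe and OH in the 1,3,5-pattern of ring A.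

## Alternatives that were turned down

**Alternative 1:** an oxalic acid linchpin for the diketone.
- Disconnection: C6–C9 and C10–C1' are cut, and C9 and C10 come together from N,N'-dimethoxy-N,N'-dimethyloxalamide A2.
- Forward key step: chromene 11 is metalated at C6 to 15, which adds to one amide group of A2. The tetrahedral chelate protects that carbon while 4-methoxyphenylmagnesium bromide A3 adds to the other amide group. Acidic work-up releases 1-[5-methoxy-7-(methoxymethoxy)-2,2-dimethyl-2H-chromen-6-yl]-2-(4-methoxyphenyl)ethane-1,2-dione A1, which has the structure of 18.
- For it: the diketone arrives at the right oxidation level. No enolisable intermediate is passed and no oxidant meets the chromene. About two steps are saved against steps 8 to 10. On the endgame this plan is stronger than the chosen one.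
- Against it: it starts from the finished, regiodefined chromene 11 and contributes nothing to ring A or the pyran, where the real difficulty lies. It shares the C6-against-C8 metalation question. Two different nucleophiles must be delivered in sequence to two equal amide groups; if the hindered aryllithium is not fully consumed, A3 adds twice to A2.
- Comparison: the chosen strategy supplies a route to 11 in which fluorine fixes every ring position, and its endgame uses two ordinary, separately controllable steps. The linchpin could be grafted on as a shortcut, but as a strategy of its own it leaves the core unsolved.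

**Alternative 2:** a propargyl ether Claisen cascade.
- Disconnection: C4–C4a is cut, and O1–C2 is broken and re-formed in the cascade. The precursor is methyl 2-hydroxy-6-(methoxymethoxy)-4-[(2-methylbut-3-yn-2-yl)oxy]benzoate A5.
- Forward key step: heating A5 causes a [3,3] shift to the ring carbon next to the chelated hydroxyl, then enolisation, a 1,5-hydrogen shift and an oxa-6π closure. The product is methyl 5-hydroxy-7-(methoxymethoxy)-2,2-dimethyl-2H-chromene-6-carboxylate A4.
- For it: the chemistry is thermal, metal-free and well understood. The C6 carbon is present from the start as the ester, so no metalation has to choose between C6 and C8. On that point it is stronger than the chosen plan.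
- Against it: A5 requires three similar phloroglucinol oxygens to be told apart before the key step. The direction of the shift depends on bond fixation by one hydrogen bond; leakage to the other ortho carbon gives an isomer that differs only in which oxygen is free. After A4 the chelated C5 hydroxyl must be methylated, and an ester flanked by two alkoxy groups must be turned into an aryl diketone, which takes several redox and C–C steps.
- Comparison: this route is longer overall and its regiocontrol is a bias. The chosen strategy buys the oxygen pattern with the methyl ether in place, and the position of ring closure is fixed by the single fluorine.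

**Alternative 3:** a Danheiser benzannulation for ring A.
- Disconnection: ring A is cut at C4a–C8a and C5–C6, with C8–C8a broken and re-formed. The partners are 3-(triisopropylsilyloxy)cyclobut-2-en-1-one A7 and 1-methoxy-5-methylhex-4-en-1-yne A8.
- Forward key step: heating A7 with A8 causes four-electron ring opening, [2+2] addition, a second ring opening and a 6π closure. The product is 3-methoxy-2-(3-methylbut-2-en-1-yl)-5-(triisopropylsilyloxy)phenol A6, which a dehydrogenative cyclisation would then turn into 9.
- For it: the place of every substituent on ring A follows from the connectivity of the two partners, and the three oxygens are born differentiated. On intrinsic regiocontrol of ring A it is at least as strong as the chosen plan.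
- Against it: both partners need several steps and are sensitive (a 1-alkoxyalkyne with a skipped alkene, a hydrolysable silyloxycyclobutenone). A benzene ring is built that can be bought with the right oxygens. The pyran is not closed in the key step, so an oxidative cyclisation is added. The route only arrives at 9 and then needs the same endgame.
- Comparison: the chosen strategy reaches 9 in five steps from a commercial phenol and closes the ring in the key step itself, so the risk is not spread over reagent syntheses.

Key step: step 5

## Route

Step 1
Reactants: 1 3-fluoro-5-methoxyphenol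
Product: 2 (3-fluoro-5-methoxyphenoxy)triisopropylsilane
Conditions: TIPSCl, imidazole, DMF, rt
Reagents that add atoms: triisopropylsilyl chloride, CC(C)[Si](Cl)(C(C)C)C(C)C
Why: Imidazole-promoted O-silylation of a phenol. The bulky silyl ether does not direct metalation and shields both of its ortho positions for step 2.

Step 2
Reactants: 2 (3-fluoro-5-methoxyphenoxy)triisopropylsilane
Product: 4 (3-fluoro-4-iodo-5-methoxyphenoxy)triisopropylsilane, via aryllithium 3 (not isolated)
Conditions: s-BuLi, THF, −78 °C; then I2, THF, −78 °C → rt
Reagents that add atoms: iodine, II
Why: Directed ortho-metalation at the C–H between F and OMe, which is the most acidic and least hindered site because both neighbours acidify it and OMe binds lithium while the silyl ether blocks the other two positions. At −78 °C the 2-fluoroaryllithium 3 should not lose LiF, and iodine traps it.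

Step 3
Reactants: 4 (3-fluoro-4-iodo-5-methoxyphenoxy)triisopropylsilane; 5 2-methylbut-3-yn-2-ol
Product: 6 4-[2-fluoro-6-methoxy-4-(triisopropylsilyloxy)phenyl]-2-methylbut-3-yn-2-ol
Conditions: PdCl2(PPh3)2 (cat.), CuI (cat.), Et3N, THF, 50 °C, degassed
Reagents that add atoms: none
Why: Sonogashira coupling of an aryl iodide with a terminal alkyne. The iodide reacts despite two ortho substituents because both are small and the slim alkyne has little steric demand.

Step 4
Reactants: 6 4-[2-fluoro-6-methoxy-4-(triisopropylsilyloxy)phenyl]-2-methylbut-3-yn-2-ol
Product: 7 (Z)-4-[2-fluoro-6-methoxy-4-(triisopropylsilyloxy)phenyl]-2-methylbut-3-en-2-ol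
Conditions: H2 (1 atm), Pd/CaCO3 poisoned with Pb(OAc)2 (Lindlar catalyst), quinoline, EtOAc, rt
Reagents that add atoms: none
Why: Lindlar semi-hydrogenation. Syn delivery of hydrogen on the catalyst surface gives the Z-alkene, and the poisoned catalyst should stop at the alkene and leave the C–F bond and the silyl ether alone.

Step 5
Reactants: 7 (Z)-4-[2-fluoro-6-methoxy-4-(triisopropylsilyloxy)phenyl]-2-methylbut-3-en-2-ol
Product: 9 5-methoxy-2,2-dimethyl-7-(triisopropylsilyloxy)-2H-chromene, via potassium alkoxide 8 (not isolated)
Conditions: KN(SiMe3)2, THF, 0 °C → 65 °C
Reagents that add atoms: none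
Why: KN(SiMe3)2 turns the tertiary alcohol into potassium alkoxide 8, whose oxygen the Z-alkene holds next to the arene. The oxygen attacks the fluorine-bearing carbon (the future C8a) and fluoride leaves; this is the known base-mediated cyclisation of fluoroarenes by a pendant alkoxide, here on a ring without a π-acceptor. Since nothing can hold the negative charge, the σ-adduct is more likely a Meisenheimer-like transition structure of a concerted or nearly concerted displacement than a lasting intermediate. The pyran ring closes in the 6-exo-trig mode at an sp2 carbon and forms O1–C8a; no stereocentre is created. The step needs attack at the C–F carbon and not at the C–OMe carbon on the other side of the side chain, nor at silicon. The C–F carbon is the more electrophilic one and fluoride is the better leaving group when addition is rate-limiting, and the C5 and C7 oxygens are meta to C8a, so they withdraw inductively without donating into the site of attack. The silyl group is hindered and para to the chain, out of reach of the alkoxide. Intramolecularity, the Z-geometry from step 4 and the gem-dimethyl group make up for the weak activation.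

Step 6
Reactants: 9 5-methoxy-2,2-dimethyl-7-(triisopropylsilyloxy)-2H-chromene
Product: 10 5-methoxy-2,2-dimethyl-2H-chromen-7-ol
Conditions: n-Bu4NF, THF, 0 °C; aqueous work-up
Reagents that add atoms: none
Why: Fluoride-mediated cleavage of an aryl silyl ether, driven by the Si–F bond; the chromene is inert to these conditions.

Step 7
Reactants: 10 5-methoxy-2,2-dimethyl-2H-chromen-7-ol
Product: 11 5-methoxy-7-(methoxymethoxy)-2,2-dimethyl-2H-chromene
Conditions: NaH, THF, 0 °C; then MOMCl, 0 °C → rt
Reagents that add atoms: chloromethyl methyl ether, COCCl
Why: Williamson-type O-alkylation of the sodium phenoxide. The acetal installed is a strong director for the next metalation and is removable by mild protic acid.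

Step 8
Reactants: 12 4-methoxyphenylacetic acid
Product: 14 N-methoxy-2-(4-methoxyphenyl)-N-methylacetamide, via acyl imidazolide 13 (not isolated)
Conditions: 1,1'-carbonyldiimidazole, CH2Cl2, rt; then MeNH(OMe)·HCl, rt
Reagents that add atoms: N,O-dimethylhydroxylamine hydrochloride, CNOC.Cl
Why: Weinreb amide formation through the acyl imidazolide. The hydrochloride protonates the released imidazole, which speeds the acyl transfer.

Step 9
Reactants: 11 5-methoxy-7-(methoxymethoxy)-2,2-dimethyl-2H-chromene; 14 N-methoxy-2-(4-methoxyphenyl)-N-methylacetamide
Product: 17 1-[5-methoxy-7-(methoxymethoxy)-2,2-dimethyl-2H-chromen-6-yl]-2-(4-methoxyphenyl)ethan-1-one, via 6-lithiochromene 15 (not isolated), via tetrahedral lithium chelate 16 (not isolated)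
Conditions: n-BuLi, THF, −20 → 0 °C; then 14, −78 → 0 °C; H2O
Reagents that add atoms: none
Why: Directed ortho-metalation by the methoxymethoxy group at C6, which is flanked by two ether oxygens that can bind lithium (O1 on the other side is a hindered tertiary-alkyl aryl ether oxygen), followed by a Weinreb ketone synthesis. Chelate 16 persists until work-up, so no second addition occurs. The selectivity for C6 over C8 and proton transfer from the amide are open points and are treated below.

Step 10
Reactants: 17 1-[5-methoxy-7-(methoxymethoxy)-2,2-dimethyl-2H-chromen-6-yl]-2-(4-methoxyphenyl)ethan-1-one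
Product: 18 1-[5-methoxy-7-(methoxymethoxy)-2,2-dimethyl-2H-chromen-6-yl]-2-(4-methoxyphenyl)ethane-1,2-dione
Conditions: SeO2, 1,4-dioxane/H2O, 90 °C
Reagents that add atoms: selenium dioxide, O=[Se]=O
Why: Riley oxidation of a deoxybenzoin to a benzil. The methylene is benzylic and alpha to the ketone and enolises towards the anisyl ring, and the chromene has no allylic C–H that the reagent could attack.

Step 11
Reactants: 18 1-[5-methoxy-7-(methoxymethoxy)-2,2-dimethyl-2H-chromen-6-yl]-2-(4-methoxyphenyl)ethane-1,2-dione
Product: 19 1-(7-hydroxy-5-methoxy-2,2-dimethyl-2H-chromen-6-yl)-2-(4-methoxyphenyl)ethane-1,2-dione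
Conditions: HCl (aq.), MeOH, 40 °C
Reagents that add atoms: none
Why: Acid-catalysed acetal exchange with methanol removes the methoxymethyl group. A protic acid is used because a Lewis acid would also cleave the C5 methyl ether ortho to C9, and the 2,2-dimethylchromene tolerates dilute acid.

## Compound list

1 | 3-fluoro-5-methoxyphenol | COc1cc(O)cc(F)c1 | starting material
2 | (3-fluoro-5-methoxyphenoxy)triisopropylsilane | COc1cc(O[Si](C(C)C)(C(C)C)C(C)C)cc(F)c1 | intermediate
3 | [2-fluoro-6-methoxy-4-(triisopropylsilyloxy)phenyl]lithium | COc1cc(O[Si](C(C)C)(C(C)C)C(C)C)cc(F)c1[Li] | intermediate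
4 | (3-fluoro-4-iodo-5-methoxyphenoxy)triisopropylsilane | COc1cc(O[Si](C(C)C)(C(C)C)C(C)C)cc(F)c1I | intermediate
5 | 2-methylbut-3-yn-2-ol | CC(C)(O)C#C | starting material
6 | 4-[2-fluoro-6-methoxy-4-(triisopropylsilyloxy)phenyl]-2-methylbut-3-yn-2-ol | COc1cc(O[Si](C(C)C)(C(C)C)C(C)C)cc(F)c1C#CC(C)(C)O | intermediate
7 | (Z)-4-[2-fluoro-6-methoxy-4-(triisopropylsilyloxy)phenyl]-2-methylbut-3-en-2-ol | COc1cc(O[Si](C(C)C)(C(C)C)C(C)C)cc(F)c1/C=C\C(C)(C)O | intermediate
8 | potassium (Z)-4-[2-fluoro-6-methoxy-4-(triisopropylsilyloxy)phenyl]-2-methylbut-3-en-2-olate | COc1cc(O[Si](C(C)C)(C(C)C)C(C)C)cc(F)c1/C=C\C(C)(C)[O-].[K+] | intermediate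
9 | 5-methoxy-2,2-dimethyl-7-(triisopropylsilyloxy)-2H-chromene | COc1cc(O[Si](C(C)C)(C(C)C)C(C)C)cc2OC(C)(C)C=Cc12 | intermediate
10 | 5-methoxy-2,2-dimethyl-2H-chromen-7-ol | COc1cc(O)cc2OC(C)(C)C=Cc12 | intermediate
11 | 5-methoxy-7-(methoxymethoxy)-2,2-dimethyl-2H-chromene | COCOc1cc2OC(C)(C)C=Cc2c(OC)c1 | intermediate
12 | 4-methoxyphenylacetic acid | COc1ccc(CC(=O)O)cc1 | starting material
13 | 1-(1H-imidazol-1-yl)-2-(4-methoxyphenyl)ethan-1-one | COc1ccc(CC(=O)n2ccnc2)cc1 | intermediate
14 | N-methoxy-2-(4-methoxyphenyl)-N-methylacetamide | COc1ccc(CC(=O)N(C)OC)cc1 | intermediate
15 | [5-methoxy-7-(methoxymethoxy)-2,2-dimethyl-2H-chromen-6-yl]lithium | COCOc1cc2OC(C)(C)C=Cc2c(OC)c1[Li] | intermediate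
16 | lithium 1-[5-methoxy-7-(methoxymethoxy)-2,2-dimethyl-2H-chromen-6-yl]-1-[methoxy(methyl)amino]-2-(4-methoxyphenyl)ethan-1-olate (racemic, transient) | COc1ccc(CC(O[Li])(N(C)OC)c2c(OCOC)cc3OC(C)(C)C=Cc3c2OC)cc1 | intermediate
17 | 1-[5-methoxy-7-(methoxymethoxy)-2,2-dimethyl-2H-chromen-6-yl]-2-(4-methoxyphenyl)ethan-1-one | COc1ccc(CC(=O)c2c(OCOC)cc3OC(C)(C)C=Cc3c2OC)cc1 | intermediate
18 | 1-[5-methoxy-7-(methoxymethoxy)-2,2-dimethyl-2H-chromen-6-yl]-2-(4-methoxyphenyl)ethane-1,2-dione | COc1ccc(C(=O)C(=O)c2c(OCOC)cc3OC(C)(C)C=Cc3c2OC)cc1 | intermediate
19 | 1-(7-hydroxy-5-methoxy-2,2-dimethyl-2H-chromen-6-yl)-2-(4-methoxyphenyl)ethane-1,2-dione | COc1ccc(C(=O)C(=O)c2c(O)cc3c(c2OC)C=CC(C)(C)O3)cc1 | target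

## Step count and least certain steps

Total step count: 11. Longest linear sequence: 10 steps (steps 1 to 7 and 9 to 11, from 1); step 8 is a one-step side branch.

**Step 5 (key step).** The most likely failure is a displacement that is too slow. The ring is electron-rich and activated only inductively, and the nucleophile is a hindered tertiary alkoxide. Forcing conditions would then let the liberated fluoride strip the silyl group, and the resulting phenoxide ring would resist attack even more.

The fallback changes the mechanism from addition–elimination to elimination–addition. It sets out from 7 and comes back at 9. Excess lithium 2,2,6,6-tetramethylpiperidide in THF (−78 °C → rt) would form the lithium alkoxide and remove the ring proton next to fluorine, the only remaining position activated by fluorine. Loss of LiF would give the aryne lithium (Z)-4-[2,3-didehydro-6-methoxy-4-(triisopropylsilyloxy)phenyl]-2-methylbut-3-en-2-olate F1. The tethered alkoxide can only reach the nearer aryne carbon, the future C8a, and addition there followed by protonation on work-up would give 9. This is the known intramolecular trapping of arynes by alkoxides.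

**Step 9.** The most likely failure is metalation at C8 in competition with C6. Both positions lie between two oxygens, and O1 holds an in-plane lone pair towards C8, while the C5 methyl group crowds C6. A second weakness is proton transfer from the benzylic methylene of 14 to the hindered aryllithium instead of addition.

The fallback turns a preference for C8 into a blocking step. It sets out from 11 and comes back at 19.
- Metalation of 11 with n-BuLi and quenching with Me3SiCl would give [5-methoxy-7-(methoxymethoxy)-2,2-dimethyl-2H-chromen-8-yl]trimethylsilane F2.
- A second metalation with s-BuLi and TMEDA can now only occur at C6. Acylation with 14 would give 1-[5-methoxy-7-(methoxymethoxy)-2,2-dimethyl-8-(trimethylsilyl)-2H-chromen-6-yl]-2-(4-methoxyphenyl)ethan-1-one F3.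
- Oxidation as in step 10 would give 1-[5-methoxy-7-(methoxymethoxy)-2,2-dimethyl-8-(trimethylsilyl)-2H-chromen-6-yl]-2-(4-methoxyphenyl)ethane-1,2-dione F4.
- The closing treatment with HCl in MeOH would remove the acetal and, by ipso-protonation at the electron-rich C8, the silyl group, and give 19.

**Step 10.** The most likely failure is oxidation away from the methylene: attack of the electrophilic selenium reagent on the C3=C4 bond, or acid-induced loss of the acetal at 90 °C followed by capture of the oxidised intermediate by the free phenol. Slow enolisation of the hindered ketone would make both worse.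

The fallback replaces the direct oxidation by enolate hydroxylation and alcohol oxidation. It sets out from 17 and comes back at 18. The potassium enolate (KN(SiMe3)2, THF, −78 °C) would be hydroxylated with 3-phenyl-2-(phenylsulfonyl)oxaziridine to the racemic benzoin 2-hydroxy-1-[5-methoxy-7-(methoxymethoxy)-2,2-dimethyl-2H-chromen-6-yl]-2-(4-methoxyphenyl)ethan-1-one F5. Dess–Martin periodinane would then oxidise F5 to 18 under neutral conditions.

**Step 4.** The most likely failure is over-reduction to the saturated chain or partial Z-to-E isomerisation if the hindered alkyne reacts slowly and the hydrogenation is pushed. Only the Z-isomer can cyclise in step 5.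

The fallback builds the Z-alkene by olefination instead of reduction. It sets out from 2 and comes back at 7.
- Aryllithium 3, made as in step 2, would be quenched with DMF to give 2-fluoro-6-methoxy-4-(triisopropylsilyloxy)benzaldehyde F6.
- A Still–Gennari olefination (methyl bis(2,2,2-trifluoroethyl)phosphonoacetate, KN(SiMe3)2, 18-crown-6, THF, −78 °C) would give methyl (Z)-3-[2-fluoro-6-methoxy-4-(triisopropylsilyloxy)phenyl]prop-2-enoate F7.
- Double addition of MeLi in the presence of CeCl3 to the ester would give 7.

## Further compounds

F1 | step 5 | lithium (Z)-4-[2,3-didehydro-6-methoxy-4-(triisopropylsilyloxy)phenyl]-2-methylbut-3-en-2-olate | COC1=C(/C=C\C(C)(C)O[Li])C#CC(O[Si](C(C)C)(C(C)C)C(C)C)=C1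
F2 | step 9 | [5-methoxy-7-(methoxymethoxy)-2,2-dimethyl-2H-chromen-8-yl]trimethylsilane | COCOc1cc(OC)c2C=CC(C)(C)Oc2c1[Si](C)(C)C
F3 | step 9 | 1-[5-methoxy-7-(methoxymethoxy)-2,2-dimethyl-8-(trimethylsilyl)-2H-chromen-6-yl]-2-(4-methoxyphenyl)ethan-1-one | COc1ccc(CC(=O)c2c(OCOC)c([Si](C)(C)C)c3OC(C)(C)C=Cc3c2OC)cc1
F4 | step 9 | 1-[5-methoxy-7-(methoxymethoxy)-2,2-dimethyl-8-(trimethylsilyl)-2H-chromen-6-yl]-2-(4-methoxyphenyl)ethane-1,2-dione | COc1ccc(C(=O)C(=O)c2c(OCOC)c([Si](C)(C)C)c3OC(C)(C)C=Cc3c2OC)cc1
F5 | step 10 | 2-hydroxy-1-[5-methoxy-7-(methoxymethoxy)-2,2-dimethyl-2H-chromen-6-yl]-2-(4-methoxyphenyl)ethan-1-one (racemic) | COc1ccc(C(O)C(=O)c2c(OCOC)cc3OC(C)(C)C=Cc3c2OC)cc1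
F6 | step 4 | 2-fluoro-6-methoxy-4-(triisopropylsilyloxy)benzaldehyde | COc1cc(O[Si](C(C)C)(C(C)C)C(C)C)cc(F)c1C=O
F7 | step 4 | methyl (Z)-3-[2-fluoro-6-methoxy-4-(triisopropylsilyloxy)phenyl]prop-2-enoate | COC(=O)/C=C\c1c(F)cc(O[Si](C(C)C)(C(C)C)C(C)C)cc1OC
A1 | alternative 1 | 1-[5-methoxy-7-(methoxymethoxy)-2,2-dimethyl-2H-chromen-6-yl]-2-(4-methoxyphenyl)ethane-1,2-dione | COc1ccc(C(=O)C(=O)c2c(OCOC)cc3OC(C)(C)C=Cc3c2OC)cc1
A2 | alternative 1 | N,N'-dimethoxy-N,N'-dimethyloxalamide | CON(C)C(=O)C(=O)N(C)OC
A3 | alternative 1 | 4-methoxyphenylmagnesium bromide | COc1ccc([Mg]Br)cc1
A4 | alternative 2 | methyl 5-hydroxy-7-(methoxymethoxy)-2,2-dimethyl-2H-chromene-6-carboxylate | COC(=O)c1c(O)c2C=CC(C)(C)Oc2cc1OCOC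
A5 | alternative 2 | methyl 2-hydroxy-6-(methoxymethoxy)-4-[(2-methylbut-3-yn-2-yl)oxy]benzoate | COC(=O)c1c(O)cc(OC(C)(C)C#C)cc1OCOC
A6 | alternative 3 | 3-methoxy-2-(3-methylbut-2-en-1-yl)-5-(triisopropylsilyloxy)phenol | COc1cc(O[Si](C(C)C)(C(C)C)C(C)C)cc(O)c1CC=C(C)C
A7 | alternative 3 | 3-(triisopropylsilyloxy)cyclobut-2-en-1-one | O=C1CC(O[Si](C(C)C)(C(C)C)C(C)C)=C1
A8 | alternative 3 | 1-methoxy-5-methylhex-4-en-1-yne | COC#CCC=C(C)C
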